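The ring atoms are C1–C10. The lactone is O–C6 and C7–C11–C12(=O), C13 is the exocyclic CH2, C14 sits on C10 and C15 on C4. The retrosynthesis cuts the C9–O acyl bond, turns C11=C13 back into a C13–NMe2 Mannich base, takes the C9 carbinol back to a ketone, and then re-bonds C4 to C9, so the ten-membered ring becomes the perimeter of a decalin.
The feature that allows this is the Z olefin C1=C10 with its two oxygenated allylic carbons C2 and C9, which fits a cyclohexene (C9-C10-C1-C2-C3-C4), while O–C9 stands 1,3 to C5. A C9 alkoxide and an equatorial C5 bromide can therefore cleave C4–C9 (Grob) and write E-C4=C5.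
The decalin is cut at C4–C5 (radical closure onto a p-quinol), at C9–OH (oxidative dearomatisation of a 3,5-dimethylphenol unit = C1–C4, C9, C10, C14, C15) and at C7–C8 (benzyl addition to a butenolide = C5, C6, C7, C11, C12).
In the forward direction the γ-lactone is present from the start of its branch, then comes the arene/dienone ring, then the temporary cyclohexane C4–C9, and the ten-membered ring last. The side-chain acid is made separately and joined after the ring expansion.
C6 comes from (S)-5-(hydroxymethyl)furan-2(5H)-one and C7 from anti conjugate addition; the trans-lactone then locks the chair that fixes the temporary centres C4, C5 and C9. C2 is set by convex-face hydride plus Mitsunobu inversion and C9 by CBS reduction.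
Z-C1=C10 comes from the six-membered ring, E-C4=C5 from the antiperiplanar fragmentation, and the side-chain Z geometry from (E)-crotonaldehyde with retentive carbonylation.

Key step: step 13

Remark 1: β is the face of H-6 and α the face of H-7. For the tricycles, "4,9-cyclo" means the extra C4–C9 bond.
Remark 2: C11 of the Mannich base is drawn as the epimer expected from anti alkylation. Either epimer converges in step 21.

Step 1
Reactants: 1 4-hydroxy-2,6-dimethylbenzaldehyde
Product: 2 4-(tert-butyldimethylsilyloxy)-2,6-dimethylbenzaldehyde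
Conditions: TBSCl, imidazole, DMF, rt
Reagents that add atoms: tert-butyldimethylsilyl chloride CC(C)(C)[Si](C)(C)Cl
Why: Standard silyl ether protection of a phenol; the aryl TBS ether should survive Grignard formation and acid and fall later to fluoride.

Step 2
Reactants: 2 4-(tert-butyldimethylsilyloxy)-2,6-dimethylbenzaldehyde
Product: 3 [4-(tert-butyldimethylsilyloxy)-2,6-dimethylphenyl]methanol
Conditions: NaBH4, MeOH, 0 °C
Reagents that add atoms: none
Why: Borohydride reduction of an aryl aldehyde; no stereocentre is formed.

Step 3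
Reactants: 3 [4-(tert-butyldimethylsilyloxy)-2,6-dimethylphenyl]methanol
Product: 4 4-(tert-butyldimethylsilyloxy)-2,6-dimethylbenzyl chloride
Conditions: SOCl2, CH2Cl2, 0 °C
Reagents that add atoms: thionyl chloride O=S(Cl)Cl
Why: Chlorodehydroxylation of an electron-rich benzylic alcohol with thionyl chloride; the chloride rather than the bromide is chosen to limit Wurtz coupling in step 5.

Step 4
Reactants: 5 (S)-5-(hydroxymethyl)furan-2(5H)-one
Product: 6 (S)-5-[(triethylsilyloxy)methyl]furan-2(5H)-one
Conditions: TESCl, imidazole, CH2Cl2, 0 °C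
Reagents that add atoms: triethylsilyl chloride CC[Si](Cl)(CC)CC
Why: Silyl ether protection; TES is chosen because a primary TES ether can be oxidised directly in step 6, and the C6 stereocentre is not touched.

Step 5
Reactants: 4 4-(tert-butyldimethylsilyloxy)-2,6-dimethylbenzyl chloride; 6 (S)-5-[(triethylsilyloxy)methyl]furan-2(5H)-one
Product: 9 (3R,4S,5S)-4-[4-(tert-butyldimethylsilyloxy)-2,6-dimethylbenzyl]-3-[(dimethylamino)methyl]-5-[(triethylsilyloxy)methyl]dihydrofuran-2(3H)-one, via benzylmagnesium chloride 7 (not isolated), via magnesium lactone enolate 8 (not isolated)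
Conditions: Mg, THF, 0 °C; CuBr·SMe2 (10 mol %), 6, THF, −78 °C; then CH2=NMe2+ I−, −78 °C → rt
Reagents that add atoms: Eschenmoser's salt C[N+](C)=C.[I-]
Why: Copper-catalysed conjugate addition of a benzylic Grignard reagent to a γ-substituted butenolide, followed by Mannich trapping of the enolate (vicinal difunctionalisation): the nucleophile should enter anti to the C6 side chain (sets C7), the iminium ion anti to the new C7 substituent (sets C11), and the Mannich base is the masked α-methylene lactone.

Step 6
Reactants: 9 all-trans Mannich lactone TES ether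
Product: 10 (2S,3S,4R)-3-[4-(tert-butyldimethylsilyloxy)-2,6-dimethylbenzyl]-4-[(dimethylamino)methyl]-5-oxotetrahydrofuran-2-carbaldehyde
Conditions: (COCl)2, DMSO, CH2Cl2, −78 → −40 °C; Et3N
Reagents that add atoms: none
Why: Swern oxidation applied directly to a primary TES ether (the activated sulfonium species desilylates and oxidises in one operation); the aryl TBS ether and the tertiary amine are inert, and the low temperature should keep the α-acyloxy aldehyde configurationally intact.

Step 7
Reactants: 10 lactone aldehyde (C5 = CHO)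
Product: 11 (3R,4S,5S)-4-[4-(tert-butyldimethylsilyloxy)-2,6-dimethylbenzyl]-5-(dibromomethyl)-3-[(dimethylamino)methyl]dihydrofuran-2(3H)-one
Conditions: P(OPh)3, Br2, CH2Cl2, −78 °C; then 10, −78 → 0 °C
Reagents that add atoms: bromine BrBr
Why: Deoxygenative gem-dibromination of an aldehyde with preformed (PhO)3PBr2; preforming the reagent leaves no free bromine for the arene, and C6 is not involved.

Step 8
Reactants: 11 gem-dibromide aryl silyl ether
Product: 12 (3R,4S,5S)-5-(dibromomethyl)-3-[(dimethylamino)methyl]-4-(4-hydroxy-2,6-dimethylbenzyl)dihydrofuran-2(3H)-one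
Conditions: TBAF, AcOH, THF, 0 °C
Reagents that add atoms: none
Why: Fluoride cleavage of an aryl silyl ether, buffered with acetic acid so that neither dehydrobromination of the CHBr2 group nor lactone opening should occur.

Step 9
Reactants: 12 dibromomethyl lactone phenol
Product: 13 (3R,4S,5S)-5-(dibromomethyl)-3-[(dimethylamino)methyl]-4-[(1-hydroxy-2,6-dimethyl-4-oxocyclohexa-2,5-dien-1-yl)methyl]dihydrofuran-2(3H)-one
Conditions: PhI(OAc)2, TFA (1.1 equiv), MeCN/H2O 4:1, 0 °C; aq NaHCO3
Reagents that add atoms: water O
Why: Hypervalent-iodine oxidative dearomatisation of a para-alkylphenol with water as nucleophile (p-quinol synthesis); protonation keeps the amine from being oxidised or from trapping the para position, and C9 is not yet stereogenic because its two dienone arms are identical.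

Step 10
Reactants: 13 p-quinol gem-dibromide
Product: 14 5β-bromo-13-(dimethylamino)-9β-hydroxy-2-oxo-4,9-cyclogermacr-1(10)-en-12,6-olide (cis-decalin; C15, Br, H-6, C11 and 9-OH β; H-5, O-6, H-7 and C10 α)
Conditions: (TMS)3SiH (1.1 equiv, syringe pump), Et3B, air, toluene (5 mM), rt
Reagents that add atoms: none
Why: Proposed new method: the silyl radical should abstract one bromine of the CHBr2 group much faster than it attacks a monobromide or adds to a carbonyl, the α-bromoalkyl radical at C5 should close 6-exo-trig onto the β-carbon C4 of the cross-conjugated dienone, and the α-keto radical at C3 should take H from the silane, so the second bromine is kept as the later nucleofuge; the trans-fused lactone allows only the chair transition state with C6–O and C7–C11 equatorial, which selects one of the two diastereotopic dienone arms (C4–CH3 axial, C9–OH cis to it) and places Br equatorial, away from the concave face; the closest known reaction types are the stannane- or silane-mediated cyclisation of haloalkyl side chains onto p-quinol-derived cyclohexadienones and the stepwise radical reduction of gem-dihalides.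

Step 11
Reactants: 14 tricyclic bromo enone
Product: 15 5β-bromo-13-(dimethylamino)-2α,9β-dihydroxy-4,9-cyclogermacr-1(10)-en-12,6-olide (C2–OH trans to C4–CH3)
Conditions: NaBH4, CeCl3·7H2O, MeOH, −78 °C
Reagents that add atoms: none
Why: Luche 1,2-reduction: hydride should reach C2 from the convex face of the cis-decalin (the concave face is screened by axial C5 and H-5), giving the alcohol trans to C4–CH3, which is the C2 epimer of what the target needs, while lactone and bromide are untouched.

Step 12
Reactants: 15 2α-allylic alcohol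
Product: 16 5β-bromo-13-(dimethylamino)-9β-hydroxy-2β-(4-nitrobenzoyloxy)-4,9-cyclogermacr-1(10)-en-12,6-olide (C2–O cis to C4–CH3)
Conditions: 4-O2NC6H4CO2H (2.5 equiv), PPh3, DIAD, THF, 0 °C → rt
Reagents that add atoms: 4-nitrobenzoic acid OC(=O)c1ccc(cc1)[N+](=O)[O-]
Why: Mitsunobu reaction: SN2 displacement of the activated pseudo-axial allylic oxygen by carboxylate from the open convex face should invert C2 to the target configuration and at the same time block C2–O for the fragmentation; SN2′ attack at fully substituted C10 and reaction of the tertiary C9–OH are not expected.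

Step 13
Reactants: 16 bromo alcohol 4-nitrobenzoate
Product: 18 (1(10)Z,4E)-13-(dimethylamino)-2-(4-nitrobenzoyloxy)-9-oxo-11,13-dihydrogermacra-1(10),4-dien-12,6-olide (C2, C6, C7 as in the target), via potassium C9-alkoxide 17 (not isolated)
Conditions: KHMDS (1.05 equiv), THF, −78 → 0 °C
Reagents that add atoms: none
Why: KHMDS converts the tertiary C9–OH into alkoxide 17, whose oxygen lone pair builds C9=O while the C4–C9 σ bond, antiperiplanar to the equatorial C5–Br bond, becomes the C4=C5 π bond and bromide leaves in one concerted heterolytic Grob fragmentation. The closest known reaction type is the Wharton fragmentation of decalin 1,3-hydroxy sulfonates or halides to (E)-cyclodec-5-enones. The ten-membered ring is closed not end to end but by ring expansion: scission of the zero bridge of the bicyclo[4.4.0]decane merges the cyclohexene C9-C10-C1-C2-C3-C4 and the cyclohexane C4-C5-C6-C7-C8-C9 into their common perimeter, with the lactone ring untouched. No stereocentre is formed (C4, C5 and C9 are erased); the new stereogenic unit E-C4=C5 is fixed because equatorial C3 is anti to C6 across C4–C5 in the chair locked by the trans-fused lactone, and Z-C1=C10 is inherited from the cyclohexene. The step needs fragmentation to beat E2, oxetane formation and acyl attack: an equatorial bromide has no antiperiplanar hydrogen, backside attack by O-9 on C5 is geometrically impossible, C2–O is blocked so that no 3-oxido-1,5-diene (anionic oxy-Cope) can arise, and only one equivalent of a non-nucleophilic base is used.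

Step 14
Reactants: 18 germacradienolide enone
Product: 19 (1(10)Z,4E)-13-(dimethylamino)-9-hydroxy-2-(4-nitrobenzoyloxy)-11,13-dihydrogermacra-1(10),4-dien-12,6-olide (C9 as in the target)
Conditions: (R)-Me-CBS (0.3 equiv), catecholborane (2.5 equiv), toluene, −78 °C; aq work-up
Reagents that add atoms: none
Why: Corey–Bakshi–Shibata reduction of an α-methyl enone (alkenyl = large group): the (R)-catalyst should deliver hydride to the face that gives 9S, which is also the face exposed on the periphery in the conformation released by the fragmentation (the other face looks at C4=C5 across the ring), so reagent and substrate control should reinforce each other.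

Step 15
Reactants: 20 (E)-crotonaldehyde
Product: 21 (Z)-2-iodobut-2-enal
Conditions: I2, K2CO3, DMAP (20 mol %), THF/H2O, rt
Reagents that add atoms: iodine II
Why: α-Iodination of an enal by amine-catalysed addition, iodination and elimination (Baylis–Hillman-type); iodine takes the place of H-2, so CHO stays trans and I becomes cis to CH3.

Step 16
Reactants: 21 (Z)-2-iodobut-2-enal
Product: 22 (Z)-2-iodobut-2-en-1-ol
Conditions: NaBH4, MeOH, 0 °C
Reagents that add atoms: none
Why: 1,2-Reduction of an α-iodo enal by borohydride; the olefin geometry is untouched.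

Step 17
Reactants: 22 (Z)-2-iodobut-2-en-1-ol
Product: 23 (Z)-tert-butyl[(2-iodobut-2-en-1-yl)oxy]dimethylsilane
Conditions: TBSCl, imidazole, CH2Cl2, rt
Reagents that add atoms: tert-butyldimethylsilyl chloride CC(C)(C)[Si](C)(C)Cl
Why: Silyl ether protection of the primary allylic alcohol so that the acid made in step 18 cannot acylate itself.

Step 18
Reactants: 23 (Z)-vinyl iodide TBS ether
Product: 24 (Z)-2-[(tert-butyldimethylsilyloxy)methyl]but-2-enoic acid
Conditions: Pd(OAc)2, dppf (5 mol %), CO (1 atm), H2O, Et3N, DMF, 50 °C; citric acid work-up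
Reagents that add atoms: carbon monoxide [C-]#[O+]; water O
Why: Palladium-catalysed hydroxycarbonylation of a vinyl iodide, which proceeds with retention at the sp2 carbon, so CO2H ends cis to CH3 (angelate-type Z geometry).

Step 19
Reactants: 19 C9 allylic alcohol; 24 (Z)-2-[(tert-butyldimethylsilyloxy)methyl]but-2-enoic acid
Product: 26 C9 (Z)-2-[(tert-butyldimethylsilyloxy)methyl]but-2-enoate of 19, via Yamaguchi mixed anhydride 25 (not isolated)
Conditions: 24, 2,4,6-Cl3C6H2COCl, Et3N, toluene, rt; then 19, DMAP, toluene, rt
Reagents that add atoms: none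
Why: Yamaguchi esterification through mixed anhydride 25; C9 keeps its configuration, and the mild temperature should limit Z→E isomerisation by reversible DMAP addition and any Cope rearrangement of the 1,5-diene.

Step 20
Reactants: 26 diester Mannich lactone
Product: 27 (1(10)Z,4E)-13-(dimethylamino)-2-hydroxy-9-{(Z)-2-[(tert-butyldimethylsilyloxy)methyl]but-2-enoyloxy}-11,13-dihydrogermacra-1(10),4-dien-12,6-olide
Conditions: K2CO3 (0.2 equiv), MeOH, 0 °C
Reagents that add atoms: none
Why: Base-catalysed transesterification: the electron-poor 4-nitrobenzoate should be cleaved far faster than the hindered conjugated C9 ester, and the lactone, still masked as Mannich base, cannot suffer Michael addition of methoxide.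

Step 21
Reactants: 27 C2 alcohol Mannich lactone
Product: 29 side-chain O-TBS ether of the target, via trimethylammonium iodide 28 (not isolated)
Conditions: MeI, THF, rt; then aq NaHCO3, EtOAc, rt
Reagents that add atoms: none
Why: Exhaustive methylation and E1cB (Hofmann-type) elimination of the β-ammonio lactone, the standard release of an α-methylene-γ-butyrolactone from its amine adduct; the C11 stereocentre is erased.

Step 22
Reactants: 29 side-chain O-TBS ether of the target
Product: 30 CNP0273961.1, (2R,6R,7S,9S,1(10)Z,4E)-2-hydroxy-9-[(Z)-2-(hydroxymethyl)but-2-enoyloxy]germacra-1(10),4,11(13)-trien-12,6-olide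
Conditions: HF·pyridine, THF, 0 °C
Reagents that add atoms: none
Why: Fluoride-mediated cleavage of the primary allylic TBS ether under non-basic conditions that should spare the Michael acceptor, both esters and the 1,5-diene.

Compound list
1 | 4-hydroxy-2,6-dimethylbenzaldehyde | Cc1cc(O)cc(C)c1C=O | starting material
2 | 4-(tert-butyldimethylsilyloxy)-2,6-dimethylbenzaldehyde | Cc1cc(O[Si](C)(C)C(C)(C)C)cc(C)c1C=O | intermediate
3 | [4-(tert-butyldimethylsilyloxy)-2,6-dimethylphenyl]methanol | Cc1cc(O[Si](C)(C)C(C)(C)C)cc(C)c1CO | intermediate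
4 | 4-(tert-butyldimethylsilyloxy)-2,6-dimethylbenzyl chloride | Cc1cc(O[Si](C)(C)C(C)(C)C)cc(C)c1CCl | intermediate
5 | (S)-5-(hydroxymethyl)furan-2(5H)-one | O=C1C=C[C@@H](CO)O1 | starting material
6 | (S)-5-[(triethylsilyloxy)methyl]furan-2(5H)-one | O=C1C=C[C@@H](CO[Si](CC)(CC)CC)O1 | intermediate
7 | 4-(tert-butyldimethylsilyloxy)-2,6-dimethylbenzylmagnesium chloride | Cc1cc(O[Si](C)(C)C(C)(C)C)cc(C)c1C[Mg]Cl | intermediate
8 | chloromagnesium enolate of the trans-4-benzyl-5-(silyloxymethyl) lactone | Cl[Mg]OC1=C[C@H](Cc2c(C)cc(O[Si](C)(C)C(C)(C)C)cc2C)[C@@H](CO[Si](CC)(CC)CC)O1 | intermediate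
9 | (3R,4S,5S) all-trans Mannich lactone, aryl TBS and primary TES ether | O=C1[C@@H](CN(C)C)[C@H](Cc2c(C)cc(O[Si](C)(C)C(C)(C)C)cc2C)[C@@H](CO[Si](CC)(CC)CC)O1 | intermediate
10 | (2S,3S,4R) lactone aldehyde (C5 = CHO) | O=C1[C@@H](CN(C)C)[C@H](Cc2c(C)cc(O[Si](C)(C)C(C)(C)C)cc2C)[C@@H](C=O)O1 | intermediate
11 | (3R,4S,5S) dibromomethyl lactone, aryl TBS ether | O=C1[C@@H](CN(C)C)[C@H](Cc2c(C)cc(O[Si](C)(C)C(C)(C)C)cc2C)[C@@H](C(Br)Br)O1 | intermediate
12 | (3R,4S,5S) dibromomethyl lactone phenol | O=C1[C@@H](CN(C)C)[C@H](Cc2c(C)cc(O)cc2C)[C@@H](C(Br)Br)O1 | intermediate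
13 | (3R,4S,5S) dibromomethyl lactone p-quinol | O=C1[C@@H](CN(C)C)[C@H](CC2(O)C(C)=CC(=O)C=C2C)[C@@H](C(Br)Br)O1 | intermediate
14 | 5β-bromo-9β-hydroxy-2-oxo-4,9-cyclogermacr-1(10)-en-12,6-olide Mannich base | C[C@@]12CC(=O)C=C(C)[C@]1(O)C[C@H]1[C@H](CN(C)C)C(=O)O[C@@H]1[C@H]2Br | intermediate
15 | 2α-alcohol of 14 (C2–OH trans to C4–CH3) | C[C@@]12C[C@H](O)C=C(C)[C@]1(O)C[C@H]1[C@H](CN(C)C)C(=O)O[C@@H]1[C@H]2Br | intermediate
16 | 2β-(4-nitrobenzoate) (C2–O cis to C4–CH3) | C[C@@]12C[C@@H](OC(=O)c3ccc(cc3)[N+](=O)[O-])C=C(C)[C@]1(O)C[C@H]1[C@H](CN(C)C)C(=O)O[C@@H]1[C@H]2Br | intermediate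
17 | potassium C9-alkoxide of 16 | C[C@@]12C[C@@H](OC(=O)c3ccc(cc3)[N+](=O)[O-])C=C(C)[C@]1([O-])C[C@H]1[C@H](CN(C)C)C(=O)O[C@@H]1[C@H]2Br.[K+] | intermediate
18 | (1(10)Z,4E)-9-oxogermacradienolide, C2 4-nitrobenzoate, Mannich base | CN(C)C[C@@H]1C(=O)O[C@@H]2/C=C(\C)C[C@@H](OC(=O)c3ccc(cc3)[N+](=O)[O-])/C=C(/C)C(=O)C[C@@H]12 | intermediate
19 | 9S alcohol of 18 | CN(C)C[C@@H]1C(=O)O[C@@H]2/C=C(\C)C[C@@H](OC(=O)c3ccc(cc3)[N+](=O)[O-])/C=C(/C)[C@@H](O)C[C@@H]12 | intermediate
20 | (E)-crotonaldehyde | C/C=C/C=O | starting material
21 | (Z)-2-iodobut-2-enal | I/C(=C\C)C=O | intermediate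
22 | (Z)-2-iodobut-2-en-1-ol | I/C(=C\C)CO | intermediate
23 | (Z)-tert-butyl[(2-iodobut-2-en-1-yl)oxy]dimethylsilane | I/C(=C\C)CO[Si](C)(C)C(C)(C)C | intermediate
24 | (Z)-2-[(tert-butyldimethylsilyloxy)methyl]but-2-enoic acid | OC(=O)/C(=C\C)CO[Si](C)(C)C(C)(C)C | intermediate
25 | mixed anhydride of 24 with 2,4,6-trichlorobenzoic acid | O=C(OC(=O)/C(=C\C)CO[Si](C)(C)C(C)(C)C)c1c(Cl)cc(Cl)cc1Cl | intermediate
26 | C9 ester, C2 4-nitrobenzoate, Mannich base | CN(C)C[C@@H]1C(=O)O[C@@H]2/C=C(\C)C[C@@H](OC(=O)c3ccc(cc3)[N+](=O)[O-])/C=C(/C)[C@@H](OC(=O)/C(=C\C)CO[Si](C)(C)C(C)(C)C)C[C@@H]12 | intermediate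
27 | C9 ester, free C2–OH, Mannich base | CN(C)C[C@@H]1C(=O)O[C@@H]2/C=C(\C)C[C@@H](O)/C=C(/C)[C@@H](OC(=O)/C(=C\C)CO[Si](C)(C)C(C)(C)C)C[C@@H]12 | intermediate
28 | trimethylammonium iodide of 27 | C[N+](C)(C)C[C@@H]1C(=O)O[C@@H]2/C=C(\C)C[C@@H](O)/C=C(/C)[C@@H](OC(=O)/C(=C\C)CO[Si](C)(C)C(C)(C)C)C[C@@H]12.[I-] | intermediate
29 | side-chain O-TBS ether of the target | C=C1C(=O)O[C@@H]2/C=C(\C)C[C@@H](O)/C=C(/C)[C@@H](OC(=O)/C(=C\C)CO[Si](C)(C)C(C)(C)C)C[C@@H]12 | intermediate
30 | CNP0273961.1 | C=C1C(=O)O[C@@H]2/C=C(\C)C[C@@H](O)/C=C(/C)[C@@H](OC(=O)/C(=C\C)CO)C[C@@H]12 | target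

Total step count: 22.
Longest linear sequence: 17 steps (steps 1–3, 5–14, 19–22).

Steps most likely to fail

1. Step 10 (bears the label). The C5 radical may take hydrogen before it reaches the fully substituted C4, the product may lose its second bromine, or the bromine-bearing radical may be too poorly nucleophilic for the enone.
The fallback sets out from 10 and returns at 18. It replaces the halogen-bearing radical by a ketyl and the bromide by a sulfonate, using known reaction types throughout.
- 10 is desilylated (TBAF, AcOH) to the phenol aldehyde F1.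
- This is dearomatised (PhI(OAc)2, TFA, aq MeCN) to the quinol aldehyde F2.
- F2 is cyclised as its O-stannyl ketyl (Bu3SnH, AIBN, benzene, 80 °C, the known reductive cyclisation of aldehydes onto activated olefins) through the same lactone-locked chair to the 5β-hydroxy enone F3.
- Selective mesylation of the secondary alcohol (MsCl, Et3N) gives the mesylate F4.
- Luche reduction then gives the 2α-alcohol F5, and Mitsunobu inversion with 4-nitrobenzoic acid gives the 2β-ester mesylate F6.
- KHMDS fragments this classical 1,3-hydroxy mesylate to 18.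

2. Step 13. The alkoxide may be diverted by acyl transfer from the C2 ester or by enolisation and isomerisation of the Z-enone, or bromide may leave too slowly at temperatures the product tolerates.
The fallback sets out from 16 and returns at 18 without any new isolable compound, and it changes heterolysis for homolysis. 16, as its trifluoroacetate salt, is treated with PhI(OAc)2 and I2 under visible light in CH2Cl2 at 0 °C (hypoiodite alkoxyl-radical fragmentation). The C9 alkoxyl radical should undergo β-scission of C4–C9, giving the conjugated enone and a tertiary C4 radical. That radical should expel the β-bromine atom at once to give C4=C5, with no base present.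

3. Step 12. Activation of the concave, neopentyl-flanked allylic alcohol may be slow, and elimination to the ring diene may compete with substitution.
The fallback sets out from 14 and returns at 16, and it replaces SN2 inversion by thermodynamic control. An equilibrating Meerwein–Ponndorf–Verley reduction (Al(OiPr)3, iPrOH, toluene, trace acetone) should favour the equatorial 2β-alcohol F7. This is then acylated with retention by 4-nitrobenzoyl chloride and pyridine to 16.

Further compounds
F1 | step 10 | phenol aldehyde | O=C1[C@@H](CN(C)C)[C@H](Cc2c(C)cc(O)cc2C)[C@@H](C=O)O1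
F2 | step 10 | quinol aldehyde | O=C1[C@@H](CN(C)C)[C@H](CC2(O)C(C)=CC(=O)C=C2C)[C@@H](C=O)O1
F3 | step 10 | 5β-hydroxy enone | C[C@@]12CC(=O)C=C(C)[C@]1(O)C[C@H]1[C@H](CN(C)C)C(=O)O[C@@H]1[C@H]2O
F4 | step 10 | mesylate | C[C@@]12CC(=O)C=C(C)[C@]1(O)C[C@H]1[C@H](CN(C)C)C(=O)O[C@@H]1[C@H]2OS(C)(=O)=O
F5 | step 10 | 2α-alcohol | C[C@@]12C[C@H](O)C=C(C)[C@]1(O)C[C@H]1[C@H](CN(C)C)C(=O)O[C@@H]1[C@H]2OS(C)(=O)=O
F6 | step 10 | 2β-ester mesylate | C[C@@]12C[C@@H](OC(=O)c3ccc(cc3)[N+](=O)[O-])C=C(C)[C@]1(O)C[C@H]1[C@H](CN(C)C)C(=O)O[C@@H]1[C@H]2OS(C)(=O)=O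
F0 | step 13 | none | none
F7 | step 12 | 2β-alcohol | C[C@@]12C[C@@H](O)C=C(C)[C@]1(O)C[C@H]1[C@H](CN(C)C)C(=O)O[C@@H]1[C@H]2Br
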